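Spiro numbering is used: ring A is C1(Me)=C2–C3(OH)–C4(Br)–C5Me2–C6, ring B is C6–C7–C8(Br)=C9(Me)–C10–C11. Everything rests on closing ring A at C3–C4. These carbons carry a trans OH/Br pair next to the C1=C2 alkene, the signature of anti HOBr addition to the distal double bond of a ring A 1,3-diene. The bond is therefore made as a C=C by ring-closing metathesis, which turns a ring B cyclohexene bearing two vinyl-terminated arms on C6 into the spiro[5.5] skeleton. The C6 centre of that precursor comes from an enantioselective Diels–Alder reaction; dehydration and regioselective bromohydrin formation complete the route.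

Key step: step 8

Assumption: the (R)-configured oxazaborolidinium catalyst of step 4 is taken as the enantiomer that leaves the re face at C2 of enal 6 open to the diene; if the first run shows the opposite sense, the (S)-catalyst is used with no other change.

Step 1
Reactants: 1 2-methylbut-1-en-3-yne
Product: 3 2-bromo-3-methylbuta-1,3-diene, via 4-bromo-3-methylbuta-1,2-diene 2 (not isolated)
Conditions: 48% aq. HBr (1.1 equiv), CuBr (5 mol%), NH4Br, 0 to 20 °C; distilled, kept cold over a trace of radical inhibitor
Reagents that add atoms: hydrogen bromide, Br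
Why: CuBr-catalysed 1,4-hydrobromination of the conjugated enyne should give allenyl bromide 2, which the same catalyst isomerises by 1,3-bromide (SN2′) shift to the conjugated 2-bromodiene, the sequence by which chloroprene is made from vinylacetylene; no stereocentre is formed.

Step 2
Reactants: 4 methyl 3,3-dimethylpent-4-enoate
Product: 5 3,3-dimethylpent-4-enal
Conditions: i-Bu2AlH (1.05 equiv), CH2Cl2, −78 °C; aq. Rochelle salt
Reagents that add atoms: none
Why: partial ester reduction with i-Bu2AlH should stop at the aldehyde because the tetrahedral aluminium hemiacetal survives at −78 °C until hydrolysis.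

Step 3
Reactants: 5 3,3-dimethylpent-4-enal
Product: 6 3,3-dimethyl-2-methylidenepent-4-enal
Conditions: 37% aq. HCHO, pyrrolidine (10 mol%), propanoic acid (10 mol%), i-PrOH, 45 °C
Reagents that add atoms: formaldehyde, C=O
Why: amine/acid-catalysed Mannich condensation (α-methylenation of an aldehyde through enamine, Mannich base and β-elimination) should act at the only α-CH2 group and cannot over-react because the product has no α-hydrogen.

Step 4
Reactants: 6 3,3-dimethyl-2-methylidenepent-4-enal; 3 2-bromo-3-methylbuta-1,3-diene
Product: 7 (1R)-3-bromo-4-methyl-1-(2-methylbut-3-en-2-yl)cyclohex-3-ene-1-carbaldehyde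
Conditions: 3 (3 equiv), (R)-3,3-diphenyl-1-(2-methylphenyl)tetrahydro-1H,3H-pyrrolo[1,2-c][1,3,2]oxazaborole (20 mol%), HNTf2 (20 mol%), CH2Cl2, −20 to 20 °C
Reagents that add atoms: none
Why: enantioselective Diels–Alder reaction of a 2-substituted acrolein under chiral oxazaborolidinium catalysis, in which the more nucleophilic diene terminus (the CH2 next to C–CH3) should bond to the enal β-carbon so that CH3 ends para and Br meta to the quaternary carbon, while the catalyst shields one enal face so that the diene adds to the re face at C2 of 6 and sets the quaternary (future C6) centre as R.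

Step 5
Reactants: 7 (1R)-3-bromo-4-methyl-1-(2-methylbut-3-en-2-yl)cyclohex-3-ene-1-carbaldehyde
Product: 8 1-[(1R)-3-bromo-4-methyl-1-(2-methylbut-3-en-2-yl)cyclohex-3-en-1-yl]ethan-1-ol (both carbinol epimers)
Conditions: MeMgBr (1.3 equiv), THF, −78 to 0 °C; aq. NH4Cl
Reagents that add atoms: methylmagnesium bromide, C[Mg]Br
Why: Grignard 1,2-addition to the aldehyde should be clean because the tetrasubstituted alkenyl bromide is inert to MeMgBr at low temperature, and the new carbinol centre, formed as a mixture, is erased in step 6.

Step 6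
Reactants: 8 1-[(1R)-3-bromo-4-methyl-1-(2-methylbut-3-en-2-yl)cyclohex-3-en-1-yl]ethan-1-ol
Product: 9 1-[(1R)-3-bromo-4-methyl-1-(2-methylbut-3-en-2-yl)cyclohex-3-en-1-yl]ethan-1-one
Conditions: Dess–Martin periodinane (1.3 equiv), CH2Cl2, 20 °C
Reagents that add atoms: none
Why: Dess–Martin oxidation of a secondary alcohol should give the methyl ketone under neutral conditions that leave the three alkenes and the quaternary centre untouched.

Step 7
Reactants: 9 1-[(1R)-3-bromo-4-methyl-1-(2-methylbut-3-en-2-yl)cyclohex-3-en-1-yl]ethan-1-one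
Product: 10 2-[(1R)-3-bromo-4-methyl-1-(2-methylbut-3-en-2-yl)cyclohex-3-en-1-yl]pent-4-en-2-ol (both carbinol epimers)
Conditions: CH2=CHCH2MgBr (2 equiv), Et2O, −78 to 0 °C; aq. NH4Cl
Reagents that add atoms: allylmagnesium bromide, C=CC[Mg]Br
Why: allyl Grignard addition through a six-membered cyclic transition state should tolerate the severe hindrance of this ketone, and both carbinol epimers are carried on because this carbon (future C1) becomes sp2 in step 9.

Step 8
Reactants: 10 2-[(1R)-3-bromo-4-methyl-1-(2-methylbut-3-en-2-yl)cyclohex-3-en-1-yl]pent-4-en-2-ol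
Product: 11 (6R)-8-bromo-1,5,5,9-tetramethylspiro[5.5]undeca-3,8-dien-1-ol (both C1 epimers)
Conditions: second-generation Grubbs catalyst RuCl2(=CHPh)(PCy3)(H2IMes) (5 mol%), CH2Cl2 (0.01 M), 40 °C
Reagents that add atoms: none
Why: Ring-closing olefin metathesis: the ruthenium benzylidene should exchange onto the unhindered allyl terminus (C3), the new alkylidene adds to the vinyl group on C5 by [2+2] cycloaddition, and cycloreversion of the ruthenacyclobutane releases the C3=C4 alkene with loss of ethylene. The closest known reaction type is ring-closing metathesis of 1,7-dienes to cyclohexenes that carry an allylic quaternary carbon. Ring A is the only ring closed, as a six-membered carbocycle by intramolecular metathesis of two monosubstituted alkenes, and the two adjacent quaternary carbons C5 and C6 favour the folded conformer (gem-dialkyl effect). No stereocentre is formed here: C3 and C4 become sp2 and receive their configuration in step 10, and both C1 epimers cyclise. The selectivity needed is for the two terminal alkenes over the ring B alkene, which is secured because the tetrasubstituted C8=C9 bromoalkene cannot form a ruthenacyclobutane. High dilution should suppress intermolecular cross-metathesis.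

Step 9
Reactants: 11 (6R)-8-bromo-1,5,5,9-tetramethylspiro[5.5]undeca-3,8-dien-1-ol
Product: 12 (6S)-8-bromo-1,5,5,9-tetramethylspiro[5.5]undeca-1,3,8-triene
Conditions: Burgess reagent (methyl N-(triethylammoniosulfonyl)carbamate, 2 equiv), toluene, 60 °C
Reagents that add atoms: none
Why: Burgess dehydration (syn elimination of the tertiary sulfamate ester) should remove the more acidic allylic C2–H and not a methyl hydrogen, giving the conjugated ring A 1,3-diene and erasing the C1 carbinol centre (the C6 descriptor changes from R to S through CIP priorities only).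

Step 10
Reactants: 12 (6S)-8-bromo-1,5,5,9-tetramethylspiro[5.5]undeca-1,3,8-triene
Product: 13 (3S,4S,6S)-4,8-dibromo-1,5,5,9-tetramethylspiro[5.5]undeca-1,8-dien-3-ol
Conditions: NBS (1.05 equiv), THF–H2O 3:1, 0 °C, dark
Reagents that add atoms: N-bromosuccinimide, O=C1CCC(=O)N1Br; water, O
Why: bromohydrin formation on a 1,3-diene, in which Br+ should add to C4 (the terminus that leaves the tertiary allyl cation spanning C3 to C1) on the face of C3=C4 syn to C7, where ring B presents its flat C7–C8=C9 edge and not the C11H2–C10H2 edge with its axial hydrogens, and water then opens the bromonium ion anti at allylic C3 (1,2-addition), which sets C4 as S and C3 as S with Br and OH trans.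

Compound list
1 | 2-methylbut-1-en-3-yne | C=C(C)C#C | starting material
2 | 4-bromo-3-methylbuta-1,2-diene | C=C=C(C)CBr | intermediate (not isolated)
3 | 2-bromo-3-methylbuta-1,3-diene | C=C(C)C(Br)=C | intermediate
4 | methyl 3,3-dimethylpent-4-enoate | COC(=O)CC(C)(C)C=C | starting material
5 | 3,3-dimethylpent-4-enal | O=CCC(C)(C)C=C | intermediate
6 | 3,3-dimethyl-2-methylidenepent-4-enal | C=CC(C)(C)C(=C)C=O | intermediate
7 | (1R)-3-bromo-4-methyl-1-(2-methylbut-3-en-2-yl)cyclohex-3-ene-1-carbaldehyde | C=CC(C)(C)[C@@]1(C=O)CCC(C)=C(Br)C1 | intermediate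
8 | 1-[(1R)-3-bromo-4-methyl-1-(2-methylbut-3-en-2-yl)cyclohex-3-en-1-yl]ethan-1-ol, both carbinol epimers | C=CC(C)(C)[C@@]1(C(C)O)CCC(C)=C(Br)C1 | intermediate
9 | 1-[(1R)-3-bromo-4-methyl-1-(2-methylbut-3-en-2-yl)cyclohex-3-en-1-yl]ethan-1-one | C=CC(C)(C)[C@@]1(C(C)=O)CCC(C)=C(Br)C1 | intermediate
10 | 2-[(1R)-3-bromo-4-methyl-1-(2-methylbut-3-en-2-yl)cyclohex-3-en-1-yl]pent-4-en-2-ol, both carbinol epimers | C=CC(C)(C)[C@@]1(C(C)(O)CC=C)CCC(C)=C(Br)C1 | intermediate
11 | (6R)-8-bromo-1,5,5,9-tetramethylspiro[5.5]undeca-3,8-dien-1-ol, both C1 epimers | CC1(O)CC=CC(C)(C)[C@]12CCC(C)=C(Br)C2 | intermediate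
12 | (6S)-8-bromo-1,5,5,9-tetramethylspiro[5.5]undeca-1,3,8-triene | CC1=CC=CC(C)(C)[C@]12CCC(C)=C(Br)C2 | intermediate
13 | (3S,4S,6S)-4,8-dibromo-1,5,5,9-tetramethylspiro[5.5]undeca-1,8-dien-3-ol | CC1=C[C@H](O)[C@@H](Br)C(C)(C)[C@]12CCC(C)=C(Br)C2 | target

Total step count: 10. Longest linear sequence: 9 steps (4 to 13, steps 2 to 10); step 1 is a one-step branch that supplies diene 3.

Steps most likely to fail

1. Step 4. The cycloaddition may stall because an α-tert-alkyl enal meets a bromine-deactivated diene, the acid catalyst may polymerise the diene, or facial control (and the methyl-versus-bromine regiocontrol) may erode. The fallback sets out from 6 and 3 and comes back at 9. The cycloaddition is run with an achiral Lewis acid (Me2AlCl, CH2Cl2, −20 °C) to give the racemic aldehyde F1. Pinnick oxidation (NaClO2, NaH2PO4, 2-methylbut-2-ene, t-BuOH–H2O) gives the racemic carboxylic acid F2. Classical resolution by crystallisation with 1-phenylethanamine (enantiomer chosen so that the salt of the (R)-acid is the less soluble one) gives the diastereomerically pure ammonium carboxylate F3. Aqueous HCl frees the (1R)-acid F4, and MeLi (2.2 equiv, Et2O, 0 °C) converts F4 directly into methyl ketone 9, so steps 5 and 6 are not needed.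

2. Step 10. Bromonium formation may occur on both faces of C3=C4, because the spiro centre distinguishes them only through the two edges of ring B, and part of the allyl cation may be captured at C1 (1,4-addition). The fallback replaces single-pass selection by a separation and recycling loop; it sets out from 12 and comes back at 12. The step 10 mixture is separated, and the wrong-face bromohydrin, (3R,4R,6S)-4,8-dibromo-1,5,5,9-tetramethylspiro[5.5]undeca-1,8-dien-3-ol F5, is acetylated (Ac2O, pyridine, 4-dimethylaminopyridine) to the bromo acetate F6. Zinc dust in acetic acid then effects reductive β-elimination of F6 back to triene 12, which is put through step 10 again.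

3. Step 9. Elimination may run into the methyl group (exocyclic alkene), or ionisation at C1 may trigger a 1,2-shift of a substituent of the neighbouring spiro carbon. The fallback installs the C1=C2 alkene regiospecifically by enol triflate coupling in place of elimination; it sets out from 7 and comes back at 12, replacing steps 5 to 9 by the same number of operations. Allylmagnesium bromide adds to aldehyde 7 to give the secondary homoallylic alcohol F7. Ring-closing metathesis under the conditions of step 8 closes C3=C4 to give the spiro cyclohexenol F8, and Dess–Martin oxidation gives the β,γ-unsaturated ketone F9. KN(SiMe3)2 and PhNTf2 (THF, −78 °C) deprotonate the doubly activated C2 position and give the dienyl triflate F10. Me2CuLi (Et2O, −20 °C) replaces the triflate by methyl to give 12, the hindered tetrasubstituted alkenyl bromide reacting more slowly.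

Further compounds
F1 | step 4 | racemic 3-bromo-4-methyl-1-(2-methylbut-3-en-2-yl)cyclohex-3-ene-1-carbaldehyde | C=CC(C)(C)C1(C=O)CCC(C)=C(Br)C1
F2 | step 4 | racemic 3-bromo-4-methyl-1-(2-methylbut-3-en-2-yl)cyclohex-3-ene-1-carboxylic acid | C=CC(C)(C)C1(C(=O)O)CCC(C)=C(Br)C1
F3 | step 4 | 1-phenylethan-1-aminium (1R)-3-bromo-4-methyl-1-(2-methylbut-3-en-2-yl)cyclohex-3-ene-1-carboxylate (the cation, a single enantiomer, is drawn without its configuration) | C=CC(C)(C)[C@@]1(C(=O)[O-])CCC(C)=C(Br)C1.CC([NH3+])c1ccccc1
F4 | step 4 | (1R)-3-bromo-4-methyl-1-(2-methylbut-3-en-2-yl)cyclohex-3-ene-1-carboxylic acid | C=CC(C)(C)[C@@]1(C(=O)O)CCC(C)=C(Br)C1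
F5 | step 10 | (3R,4R,6S)-4,8-dibromo-1,5,5,9-tetramethylspiro[5.5]undeca-1,8-dien-3-ol | CC1=C[C@@H](O)[C@H](Br)C(C)(C)[C@]12CCC(C)=C(Br)C2
F6 | step 10 | (3R,4R,6S)-4,8-dibromo-1,5,5,9-tetramethylspiro[5.5]undeca-1,8-dien-3-yl acetate | CC1=C[C@@H](OC(C)=O)[C@H](Br)C(C)(C)[C@]12CCC(C)=C(Br)C2
F7 | step 9 | 1-[(1R)-3-bromo-4-methyl-1-(2-methylbut-3-en-2-yl)cyclohex-3-en-1-yl]but-3-en-1-ol, both carbinol epimers | C=CC(C)(C)[C@@]1(C(O)CC=C)CCC(C)=C(Br)C1
F8 | step 9 | (6R)-8-bromo-5,5,9-trimethylspiro[5.5]undeca-3,8-dien-1-ol, both C1 epimers | OC1CC=CC(C)(C)[C@]12CCC(C)=C(Br)C2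
F9 | step 9 | (6R)-8-bromo-5,5,9-trimethylspiro[5.5]undeca-3,8-dien-1-one | O=C1CC=CC(C)(C)[C@]12CCC(C)=C(Br)C2
F10 | step 9 | (6R)-8-bromo-5,5,9-trimethylspiro[5.5]undeca-1,3,8-trien-1-yl trifluoromethanesulfonate | FC(F)(F)S(=O)(=O)OC1=CC=CC(C)(C)[C@]12CCC(C)=C(Br)C2
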